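**Retrosynthetic overview**
1. Target ⇐ C6–C7 bond formed last: Ni/Cr ring closure of a C7 alkenyl bromide onto a C6 epoxy aldehyde; the ten-membered carbocycle and the butenolide (by acyl transfer from a four-membered lactone) form in the same operation, then O13 is acetylated.
2. Epoxy aldehyde ⇐ (E)-enal by aminocatalytic asymmetric epoxidation (C4, C5); (Z)-bromoalkylidene four-membered lactone ⇐ propargylic alcohol by bromopalladation–cyclocarbonylation (C11–C12, C7–Br).
3. C2–C3 and the (E)-C4=C5 olefin ⇐ palladium-catalysed decarboxylative allylation of an allyl β-keto ester; C1–C2 ⇐ Claisen condensation of an acetate enolate with a γ-lactone; O8 angelate by esterification.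
4. γ-Lactone ⇐ ynone: oxazaborolidine-catalysed reduction sets C8 (first stereocenter), trans-methylation of the lactone enolate sets C10; ynone ⇐ acid chloride + alkyne.
5. Ring order: temporary γ-lactone (C1/O8) → four-membered lactone (C12/O13) → oxirane → ten-membered carbocycle and butenolide together.

Atom labels C1–C15 follow germacrane numbering of the target (C1 ketone, C4/C5 epoxide, C6 lactone carbinol, C7=C11, C8 angelate carbinol, C10 CH(CH3), C12 lactone C=O, C13 CH2OAc).
Assumption: in the oxazaborolidine reduction the alkynyl group behaves as the smaller ketone substituent; if the opposite sense is found, the enantiomeric catalyst is used.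

**Step 1**
Reactants: 1 methyl 4-chloro-4-oxobutanoate; 2 tert-butyldimethyl(prop-2-yn-1-yloxy)silane
Product: 3 methyl 7-[(tert-butyldimethylsilyl)oxy]-4-oxohept-5-ynoate
Conditions: PdCl2(PPh3)2 (2 mol%), CuI (4 mol%), Et3N, THF, rt
Reagents that add atoms: none
Why: Acyl Sonogashira coupling of the acid chloride with the terminal alkyne gives the ynone (C7–C8 bond) without touching the methyl ester or silyl ether, and no stereocenter is formed.

**Step 2**
Reactants: 3 methyl 7-[(tert-butyldimethylsilyl)oxy]-4-oxohept-5-ynoate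
Product: 5 (5S)-5-{3-[(tert-butyldimethylsilyl)oxy]prop-1-yn-1-yl}oxolan-2-one, via hydroxy ester 4 (not isolated)
Conditions: (3aS)-1-methyl-3,3-diphenyltetrahydro-1H,3H-pyrrolo[1,2-c][1,3,2]oxazaborole (15 mol%), BH3·SMe2, THF, −30 °C; then p-toluenesulfonic acid monohydrate (5 mol%), CH2Cl2, rt
Reagents that add atoms: none
Why: Corey–Bakshi–Shibata reduction, in which the oxazaborolidine–borane complex binds the ketone anti to the larger CH2CH2CO2Me chain and delivers hydride to one face, sets C8 as S under catalyst control (the first stereocenter), and the γ-hydroxy ester then lactonizes under acid catalysis.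

**Step 3**
Reactants: 5 (5S)-5-{3-[(tert-butyldimethylsilyl)oxy]prop-1-yn-1-yl}oxolan-2-one
Product: 7 (3R,5S)-3-methyl-5-{3-[(tert-butyldimethylsilyl)oxy]prop-1-yn-1-yl}oxolan-2-one, via lithium enolate 6 (not isolated)
Conditions: LiN(iPr)2, THF, −78 °C; then MeI, −78 → −40 °C
Reagents that add atoms: iodomethane, CI
Why: Diastereoselective enolate alkylation (1,3-induction), with iodomethane attacking the face anti to the C8 alkynyl group, gives the trans-2,4-disubstituted lactone and sets C10 as R.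

**Step 4**
Reactants: 8 isopropenylmagnesium bromide (CH2=C(CH3)MgBr); 9 2,2-dimethoxyacetaldehyde
Product: 11 1,1-dimethoxy-3-methylbut-3-en-2-yl acetate (racemic), via magnesium alkoxide 10 (not isolated)
Conditions: THF, −78 → 0 °C; then Ac2O, 0 °C → rt
Reagents that add atoms: acetic anhydride, CC(=O)OC(C)=O
Why: Grignard 1,2-addition to the aldehyde followed by in situ O-acetylation gives the allylic acetate, whose racemic carbinol carbon becomes sp2 in step 6.

**Step 5**
Reactants: 7 (3R,5S)-3-methyl-5-{3-[(tert-butyldimethylsilyl)oxy]prop-1-yn-1-yl}oxolan-2-one; 11 1,1-dimethoxy-3-methylbut-3-en-2-yl acetate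
Product: 13 1,1-dimethoxy-3-methylbut-3-en-2-yl (4R,6S)-9-[(tert-butyldimethylsilyl)oxy]-6-hydroxy-4-methyl-3-oxonon-7-ynoate (both epimers at the allylic ester carbon), via lithium enolate 12 (not isolated)
Conditions: 11, LiN(iPr)2 (2.2 equiv), THF, −78 °C; then 7, −78 → −30 °C; aq. NH4Cl
Reagents that add atoms: none
Why: Crossed Claisen condensation, in which the acetate lithium enolate acylates on the lactone carbonyl, forms C1–C2 and frees the C8 hydroxyl at a temperature low enough to avoid C10 epimerization or Ireland–Claisen rearrangement of the enolate.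

**Step 6**
Reactants: 13 1,1-dimethoxy-3-methylbut-3-en-2-yl (4R,6S)-9-[(tert-butyldimethylsilyl)oxy]-6-hydroxy-4-methyl-3-oxonon-7-ynoate
Product: 14 (2E,7R,9S)-12-[(tert-butyldimethylsilyl)oxy]-9-hydroxy-1,1-dimethoxy-3,7-dimethyldodec-2-en-10-yn-6-one
Conditions: Pd(PPh3)4 (5 mol%), THF, rt → 40 °C
Reagents that add atoms: none
Why: Tsuji decarboxylative allylation (palladium-catalysed Carroll reaction): ionization to a π-allyl complex, loss of CO2 to give the C2 enolate regiospecifically, and attack at the unsubstituted allyl terminus remote from the acetal form C2–C3 and, through the favoured syn π-allyl, the (E)-C4=C5 olefin, leaving C8 and C10 untouched.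

**Step 7**
Reactants: 14 (2E,7R,9S)-12-[(tert-butyldimethylsilyl)oxy]-9-hydroxy-1,1-dimethoxy-3,7-dimethyldodec-2-en-10-yn-6-one; 15 angelic acid [(2Z)-2-methylbut-2-enoic acid]
Product: 17 (2E,7R,9S)-12-[(tert-butyldimethylsilyl)oxy]-1,1-dimethoxy-3,7-dimethyl-6-oxododec-2-en-10-yn-9-yl (2Z)-2-methylbut-2-enoate, via mixed anhydride 16 (not isolated)
Conditions: 15, 2,4,6-trichlorobenzoyl chloride, Et3N, toluene, rt; then 14, 60 °C
Reagents that add atoms: none
Why: Yamaguchi-type mixed-anhydride esterification without a nucleophilic catalyst acylates the C8 hydroxyl with retention and avoids Z to E isomerization of the angelate.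

**Step 8**
Reactants: 17 (2E,7R,9S)-12-[(tert-butyldimethylsilyl)oxy]-1,1-dimethoxy-3,7-dimethyl-6-oxododec-2-en-10-yn-9-yl (2Z)-2-methylbut-2-enoate
Product: 18 (2E,7R,9S)-12-hydroxy-3,7-dimethyl-1,6-dioxododec-2-en-10-yn-9-yl (2Z)-2-methylbut-2-enoate
Conditions: 48% aq. HF, MeCN, 0 °C → rt
Reagents that add atoms: water, O
Why: Acidic deprotection in which aqueous HF cleaves the primary silyl ether and hydrolyses the α,β-unsaturated dimethyl acetal to the (E)-enal in one operation, leaving the angelate and the ketone intact.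

**Step 9**
Reactants: 18 (2E,7R,9S)-12-hydroxy-3,7-dimethyl-1,6-dioxododec-2-en-10-yn-9-yl (2Z)-2-methylbut-2-enoate
Product: 19 (2S,4R,8E)-1-bromo-4,8-dimethyl-5,10-dioxo-1-[(Z)-2-oxooxetan-3-ylidene]dec-8-en-2-yl (2Z)-2-methylbut-2-enoate
Conditions: PdBr2 (10 mol%), CuBr2 (3 equiv), CO (1 atm), THF, rt
Reagents that add atoms: carbon monoxide, [C-]#[O+]; CuBr2 (copper dibromide), Br[Cu]Br
Why: Halopalladation–cyclocarbonylation of a 2-alkyn-1-ol (the bromide counterpart of the PdCl2/CuCl2 reaction): cis-bromopalladation puts bromine on C7 and palladium on C11, CO insertion and capture by the C13 hydroxyl close the four-membered lactone with bromine cis to the C12 carbonyl (Z), and CuBr2 returns zerovalent palladium to the divalent state.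

**Step 10**
Reactants: 19 (2S,4R,8E)-1-bromo-4,8-dimethyl-5,10-dioxo-1-[(Z)-2-oxooxetan-3-ylidene]dec-8-en-2-yl (2Z)-2-methylbut-2-enoate
Product: 20 (2S,4R)-1-bromo-7-[(2R,3S)-3-formyl-2-methyloxiran-2-yl]-4-methyl-5-oxo-1-[(Z)-2-oxooxetan-3-ylidene]heptan-2-yl (2Z)-2-methylbut-2-enoate
Conditions: (S)-2-{bis[3,5-bis(trifluoromethyl)phenyl][(trimethylsilyl)oxy]methyl}pyrrolidine (10 mol%), 35% aq. H2O2, CH2Cl2, rt
Reagents that add atoms: hydrogen peroxide, OO
Why: Aminocatalytic asymmetric epoxidation of an enal (iminium activation for conjugate addition of hydrogen peroxide, then enamine ring closure), in which the bulky (S)-diarylprolinol silyl ether shields one face of the (E)-iminium ion, sets the trans C4/C5 epoxide in the (4R,5R) sense of the target under catalyst control.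

**Step 11**
Reactants: 20 (2S,4R)-1-bromo-7-[(2R,3S)-3-formyl-2-methyloxiran-2-yl]-4-methyl-5-oxo-1-[(Z)-2-oxooxetan-3-ylidene]heptan-2-yl (2Z)-2-methylbut-2-enoate
Product: 23 CNP0229937.2 [(4R,5R,6S,8S,10R)-13-acetoxy-8-angeloyloxy-4,5-epoxy-1-oxogermacr-7(11)-en-12,6-olide], via ring-closed hydroxy lactone 21 (not isolated), via 13-hydroxy butenolide 22 (not isolated)
Conditions: CrCl2 (8 equiv), NiCl2 (2 mol%), DMF–THF (3:1), rt, 20 added over 12 h (2 mM final); then pyridine, Ac2O, 4-(dimethylamino)pyridine (5 mol%), 0 °C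
Reagents that add atoms: acetic anhydride, CC(=O)OC(C)=O
Why: Proposed new method: a Nozaki–Hiyama–Kishi ring closure coupled to strain-release translactonization, in which the C7 alkenylchromium formed from the activated bromide adds to the tethered epoxy aldehyde with the chain forced to approach anti to the epoxide oxygen and the chromium-bound carbonyl oxygen turned toward H5 and away from the C15 methyl (hence 6S, threo to the epoxide), after which the C6 chromium alkoxide, held cis to C12, opens the strained four-membered lactone to give the butenolide and a C13 alkoxide that is acetylated in the same flask; the closest known reactions are the Nozaki–Hiyama–Kishi coupling of (Z)-β-haloacrylates with aldehydes to give butenolides and chromium-mediated ten-membered ring closures onto epoxy aldehydes.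

**Compound list**
1 | methyl 4-chloro-4-oxobutanoate | COC(=O)CCC(Cl)=O | starting material
2 | tert-butyldimethyl(prop-2-yn-1-yloxy)silane | C#CCO[Si](C)(C)C(C)(C)C | starting material
3 | methyl 7-[(tert-butyldimethylsilyl)oxy]-4-oxohept-5-ynoate | COC(=O)CCC(=O)C#CCO[Si](C)(C)C(C)(C)C | intermediate
4 | methyl (4S)-7-[(tert-butyldimethylsilyl)oxy]-4-hydroxyhept-5-ynoate | COC(=O)CC[C@H](O)C#CCO[Si](C)(C)C(C)(C)C | intermediate
5 | (5S)-5-{3-[(tert-butyldimethylsilyl)oxy]prop-1-yn-1-yl}oxolan-2-one | O=C1CC[C@@H](C#CCO[Si](C)(C)C(C)(C)C)O1 | intermediate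
6 | lithium enolate of 5 [lithium (5S)-5-{3-[(tert-butyldimethylsilyl)oxy]prop-1-yn-1-yl}-4,5-dihydrofuran-2-olate] | [Li+].[O-]C1=CC[C@@H](C#CCO[Si](C)(C)C(C)(C)C)O1 | intermediate
7 | (3R,5S)-3-methyl-5-{3-[(tert-butyldimethylsilyl)oxy]prop-1-yn-1-yl}oxolan-2-one (trans) | O=C1[C@H](C)C[C@@H](C#CCO[Si](C)(C)C(C)(C)C)O1 | intermediate
8 | isopropenylmagnesium bromide | CC(=C)[Mg]Br | starting material
9 | 2,2-dimethoxyacetaldehyde | COC(OC)C=O | starting material
10 | bromomagnesium 1,1-dimethoxy-3-methylbut-3-en-2-olate (racemic) | COC(OC)C([O-])C(C)=C.[Mg+2].[Br-] | intermediate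
11 | 1,1-dimethoxy-3-methylbut-3-en-2-yl acetate (racemic) | COC(OC)C(OC(C)=O)C(C)=C | intermediate
12 | lithium enolate of 11 [lithium 1-[(1,1-dimethoxy-3-methylbut-3-en-2-yl)oxy]ethen-1-olate] | [Li+].[O-]C(=C)OC(C(OC)OC)C(C)=C | intermediate
13 | 1,1-dimethoxy-3-methylbut-3-en-2-yl (4R,6S)-9-[(tert-butyldimethylsilyl)oxy]-6-hydroxy-4-methyl-3-oxonon-7-ynoate (epimers at the allylic ester carbon) | C=C(C)C(C(OC)OC)OC(=O)CC(=O)[C@H](C)C[C@H](O)C#CCO[Si](C)(C)C(C)(C)C | intermediate
14 | (2E,7R,9S)-12-[(tert-butyldimethylsilyl)oxy]-9-hydroxy-1,1-dimethoxy-3,7-dimethyldodec-2-en-10-yn-6-one | COC(OC)/C=C(\C)CCC(=O)[C@H](C)C[C@H](O)C#CCO[Si](C)(C)C(C)(C)C | intermediate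
15 | angelic acid [(2Z)-2-methylbut-2-enoic acid] | C/C=C(/C)C(=O)O | starting material
16 | (2Z)-2-methylbut-2-enoic 2,4,6-trichlorobenzoic anhydride | C/C=C(/C)C(=O)OC(=O)c1c(Cl)cc(Cl)cc1Cl | intermediate
17 | (2E,7R,9S)-12-[(tert-butyldimethylsilyl)oxy]-1,1-dimethoxy-3,7-dimethyl-6-oxododec-2-en-10-yn-9-yl (2Z)-2-methylbut-2-enoate | C/C=C(/C)C(=O)O[C@H](C#CCO[Si](C)(C)C(C)(C)C)C[C@@H](C)C(=O)CC/C(C)=C/C(OC)OC | intermediate
18 | (2E,7R,9S)-12-hydroxy-3,7-dimethyl-1,6-dioxododec-2-en-10-yn-9-yl (2Z)-2-methylbut-2-enoate | C/C=C(/C)C(=O)O[C@H](C#CCO)C[C@@H](C)C(=O)CC/C(C)=C/C=O | intermediate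
19 | (2S,4R,8E)-1-bromo-4,8-dimethyl-5,10-dioxo-1-[(Z)-2-oxooxetan-3-ylidene]dec-8-en-2-yl (2Z)-2-methylbut-2-enoate (Br cis to the lactone C=O) | C/C=C(/C)C(=O)O[C@H](/C(Br)=C1\COC1=O)C[C@@H](C)C(=O)CC/C(C)=C/C=O | intermediate
20 | (2S,4R)-1-bromo-7-[(2R,3S)-3-formyl-2-methyloxiran-2-yl]-4-methyl-5-oxo-1-[(Z)-2-oxooxetan-3-ylidene]heptan-2-yl (2Z)-2-methylbut-2-enoate | C/C=C(/C)C(=O)O[C@H](/C(Br)=C1\COC1=O)C[C@@H](C)C(=O)CC[C@@]2(C)O[C@@H]2C=O | intermediate
21 | (4R,5R,6S,8S,10R)-8-angeloyloxy-4,5-epoxy-6-hydroxy-1-oxogermacr-7(11)-en-12,13-olide (four-membered lactone, C6 cis to C12) | C/C=C(/C)C(=O)O[C@H]1C[C@@H](C)C(=O)CC[C@@]2(C)O[C@@H]2[C@@H](O)/C1=C3\C(=O)OC3 | intermediate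
22 | (4R,5R,6S,8S,10R)-8-angeloyloxy-4,5-epoxy-13-hydroxy-1-oxogermacr-7(11)-en-12,6-olide | C/C=C(/C)C(=O)O[C@H]1C[C@@H](C)C(=O)CC[C@@]2(C)O[C@@H]2[C@H]2OC(=O)C(CO)=C12 | intermediate
23 | CNP0229937.2, (4R,5R,6S,8S,10R)-13-acetoxy-8-angeloyloxy-4,5-epoxy-1-oxogermacr-7(11)-en-12,6-olide | C/C=C(/C)C(=O)O[C@H]1C[C@@H](C)C(=O)CC[C@@]2(C)O[C@@H]2[C@H]2OC(=O)C(COC(C)=O)=C12 | target

**Step count and risks**
Total step count: 11. Longest linear sequence: 10 (steps 1, 2, 3, 5, 6, 7, 8, 9, 10, 11); step 4 is a one-step branch.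

The three steps most likely to fail:

Step 11 (the proposed new ring closure). Risks are slow nickel insertion into the hindered tetrasubstituted bromide, the wrong face at C6, and premature opening of the four-membered lactone. The fallback uses known reaction types only and sets out from 20. Methanolysis of the four-membered lactone (MeOH, Et3N, 0 °C) gives the hydroxy methyl ester F1. Acetylation (Ac2O, pyridine) gives the acetoxymethyl bromo enoate F2. A conventional CrCl2/NiCl2 coupling of this (Z)-β-bromo enoate with the aldehyde under high dilution then gives the ring-closed hydroxy ester F3, which lactonizes with loss of methanol and comes back to the route at 23. This separates acyl transfer from ring closure and installs the acetate before cyclization.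

Step 9 (bromo-cyclocarbonylation on a polyfunctional substrate). Risks are α-bromination of the ketone by CuBr2, HBr damage to the enal, and a sluggish bromide variant. The fallback sets out from 18. The chloride version of the carbonylation (PdCl2, CuCl2, CO, THF) gives the chloro lactone F4. Stannylation with Me3SnSnMe3 and Pd(PPh3)4 gives the stannyl lactone F5. Bromodestannylation with N-bromosuccinimide proceeds with retention and comes back to the route at 19.

Step 10 (aminocatalytic epoxidation next to a four-membered lactone). Risks are E/Z scrambling of the β,β-disubstituted enal through the dienamine (lower diastereomeric ratio) and attack of peroxide or amine on the lactone or the bromoalkylidene. The fallback sets out from 19. NaBH4 (EtOH–CH2Cl2, −78 °C) reduces only the aldehyde to the allylic alcohol F6. Stereospecific Sharpless epoxidation (Ti(OiPr)4, D-(−)-diethyl tartrate, t-BuOOH, 4 Å sieves, CH2Cl2, −20 °C) gives the epoxy alcohol F7. Dess–Martin periodinane oxidation comes back to the route at 20.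

**Further compounds**
F1 | step 11 | methyl (2Z,4S,6R)-3-bromo-9-[(2R,3S)-3-formyl-2-methyloxiran-2-yl]-2-(hydroxymethyl)-6-methyl-4-{[(2Z)-2-methylbut-2-enoyl]oxy}-7-oxonon-2-enoate | C/C=C(/C)C(=O)O[C@H](/C(Br)=C(\CO)C(=O)OC)C[C@@H](C)C(=O)CC[C@@]1(C)O[C@@H]1C=O
F2 | step 11 | methyl (2Z,4S,6R)-2-(acetoxymethyl)-3-bromo-9-[(2R,3S)-3-formyl-2-methyloxiran-2-yl]-6-methyl-4-{[(2Z)-2-methylbut-2-enoyl]oxy}-7-oxonon-2-enoate | C/C=C(/C)C(=O)O[C@H](/C(Br)=C(\COC(C)=O)C(=O)OC)C[C@@H](C)C(=O)CC[C@@]1(C)O[C@@H]1C=O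
F3 | step 11 | methyl (4R,5R,6S,8S,10R)-13-acetoxy-8-angeloyloxy-4,5-epoxy-6-hydroxy-1-oxogermacr-7(11)-en-12-oate (C6 cis to C12) | C/C=C(/C)C(=O)O[C@H]1C[C@@H](C)C(=O)CC[C@@]2(C)O[C@@H]2[C@@H](O)/C1=C(/COC(C)=O)C(=O)OC
F4 | step 9 | (2S,4R,8E)-1-chloro-4,8-dimethyl-5,10-dioxo-1-[(Z)-2-oxooxetan-3-ylidene]dec-8-en-2-yl (2Z)-2-methylbut-2-enoate | C/C=C(/C)C(=O)O[C@H](/C(Cl)=C1\COC1=O)C[C@@H](C)C(=O)CC/C(C)=C/C=O
F5 | step 9 | (2S,4R,8E)-4,8-dimethyl-5,10-dioxo-1-[(Z)-2-oxooxetan-3-ylidene]-1-(trimethylstannyl)dec-8-en-2-yl (2Z)-2-methylbut-2-enoate | C/C=C(/C)C(=O)O[C@H](/C([Sn](C)(C)C)=C1\COC1=O)C[C@@H](C)C(=O)CC/C(C)=C/C=O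
F6 | step 10 | (2S,4R,8E)-1-bromo-10-hydroxy-4,8-dimethyl-5-oxo-1-[(Z)-2-oxooxetan-3-ylidene]dec-8-en-2-yl (2Z)-2-methylbut-2-enoate | C/C=C(/C)C(=O)O[C@H](/C(Br)=C1\COC1=O)C[C@@H](C)C(=O)CC/C(C)=C/CO
F7 | step 10 | (2S,4R)-1-bromo-7-[(2R,3R)-3-(hydroxymethyl)-2-methyloxiran-2-yl]-4-methyl-5-oxo-1-[(Z)-2-oxooxetan-3-ylidene]heptan-2-yl (2Z)-2-methylbut-2-enoate | C/C=C(/C)C(=O)O[C@H](/C(Br)=C1\COC1=O)C[C@@H](C)C(=O)CC[C@@]2(C)O[C@@H]2CO
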